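## Retrosynthetic overview

1. The target comes from global deprotection (fluoride, then hydrogenolysis) of a fully benzyl/silyl-protected biflavan.
2. The protected biflavan comes from a seco bis(phenol) diol: one double Mitsunobu etherification closes pyran ring C (upper unit) and pyran ring F (lower unit) together, with inversion at C2 of each unit.
3. The seco diol comes from two Felkin-controlled aryl Grignard additions (rings B and E) to lactols, placed before and after a Friedel–Crafts union at C4; a temporary lactol ring enforces the 3,4-trans interflavan bond.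
4. Both halves come from one lactol, made by a D-proline anti-aldol of silyloxyacetaldehyde with 3,4-bis(benzyloxy)-2-hydroxybenzaldehyde (source of rings A and D and of the C3/C4 oxygen stereocentres).
5. Ring order: aromatic rings A, B, D, E are bought; temporary lactol rings form in step 2 and are opened again in steps 4 and 7; rings C and F form last, together, in step 8.

Assumption: hemiacetal (lactol) carbons are equilibrating anomer mixtures and carry no stereo label; compounds 3, 8 and 13 are taken as commercial.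

## Route

Step 1
Reactants: 1 2,3,4-trihydroxybenzaldehyde
Product: 2 3,4-bis(benzyloxy)-2-hydroxybenzaldehyde
Conditions: BnBr (2.1 equiv), K2CO3 (2.1 equiv), DMF, 0 °C → rt
Reagents that add atoms: benzyl bromide, BrCc1ccccc1
Why: Williamson etherification; the 2-OH is hydrogen-bonded to the aldehyde and is the least acidic and least nucleophilic, so the 4- and 3-OH are benzylated selectively.

Step 2
Reactants: 2 3,4-bis(benzyloxy)-2-hydroxybenzaldehyde; 3 (tert-butyldimethylsilyloxy)acetaldehyde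
Product: 5 (3R,4R)-7,8-bis(benzyloxy)-3-[(tert-butyldimethylsilyl)oxy]chromane-2,4-diol (anomer mixture), via open-chain anti-aldol adduct 4 (not isolated)
Conditions: D-proline (20 mol %), DMF, 4 °C, 3 (2 equiv) added over 24 h
Reagents that add atoms: none
Why: Proposed new method: the E-enamine of 3 with D-proline adds to aldehyde 2 through the hydrogen-bonded chair (Houk–List) transition state, giving the anti-aldol (2R,3R), which the ortho-phenol traps at once as the six-membered lactol (3,4-cis oxygens), removing it from retro-aldol equilibrium; the closest known reactions are the proline-catalysed anti cross-aldol of α-silyloxyacetaldehyde donors and aldol–hemiacetalisation cascades of salicylaldehydes.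

Step 3
Reactants: 5 (3R,4R)-7,8-bis(benzyloxy)-3-[(tert-butyldimethylsilyl)oxy]chromane-2,4-diol
Product: 7 (3R,4R)-7,8-bis(benzyloxy)-3,4-bis[(tert-butyldimethylsilyl)oxy]chroman-2-ol (anomer mixture), via tris-silyl ether 6 (not isolated)
Conditions: TBSOTf (2.5 equiv), 2,6-lutidine, CH2Cl2, −78 → 0 °C; then Bu4NF/AcOH (1:1, 1.1 equiv), THF, −20 °C
Reagents that add atoms: tert-butyldimethylsilyl trifluoromethanesulfonate, CC(C)(C)[Si](C)(C)OS(=O)(=O)C(F)(F)F
Why: Exhaustive silylation followed by selective cleavage of the far more labile anomeric silyl acetal with buffered fluoride leaves the benzylic 4-O protected; no stereocentre is touched.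

Step 4
Reactants: 7 (3R,4R)-7,8-bis(benzyloxy)-3,4-bis[(tert-butyldimethylsilyl)oxy]chroman-2-ol; 8 4-bromo-1,2-bis(benzyloxy)benzene
Product: 10 (1S,2S,3R)-3-[3,4-bis(benzyloxy)-2-hydroxyphenyl]-1-[3,4-bis(benzyloxy)phenyl]-2,3-bis[(tert-butyldimethylsilyl)oxy]propan-1-ol, via 3,4-bis(benzyloxy)phenylmagnesium bromide 9 (not isolated)
Conditions: 8, Mg, THF, 40 °C; then 7, THF, −78 → −20 °C (4 equiv of 9); aq NH4Cl
Reagents that add atoms: none
Why: Grignard addition to the ring-opened hydroxy-aldehyde tautomer of the lactol under Felkin–Anh (non-chelation) control by the bulky α-silyloxy group, reinforced by the anti β-silyloxy group, gives the 1,2-anti carbinol (1S) and installs ring E.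

Step 5
Reactants: 5 (3R,4R)-7,8-bis(benzyloxy)-3-[(tert-butyldimethylsilyl)oxy]chromane-2,4-diol
Product: 11 (3S,4S)-4-(benzylsulfanyl)-7,8-bis(benzyloxy)-3-[(tert-butyldimethylsilyl)oxy]chroman-2-ol (anomer mixture)
Conditions: BnSH (1.5 equiv), AcOH, CH2Cl2, rt
Reagents that add atoms: phenylmethanethiol, SCc1ccccc1
Why: Acid-catalysed SN1 thioetherification at the benzylic C4 via the para-alkoxybenzyl cation, the thiol entering trans to the 3-silyloxy group; the hemiacetal is not exchanged under these mild conditions and the C4 configuration is irrelevant because the cation is regenerated in step 6.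

Step 6
Reactants: 11 (3S,4S)-4-(benzylsulfanyl)-7,8-bis(benzyloxy)-3-[(tert-butyldimethylsilyl)oxy]chroman-2-ol; 10 (1S,2S,3R)-3-[3,4-bis(benzyloxy)-2-hydroxyphenyl]-1-[3,4-bis(benzyloxy)phenyl]-2,3-bis[(tert-butyldimethylsilyl)oxy]propan-1-ol
Product: 12 (3R,4R)-7,8-bis(benzyloxy)-4-{2,3-bis(benzyloxy)-5-[(1R,2S,3S)-3-[3,4-bis(benzyloxy)phenyl]-1,2-bis[(tert-butyldimethylsilyl)oxy]-3-hydroxypropyl]-4-hydroxyphenyl}-3-[(tert-butyldimethylsilyl)oxy]chroman-2-ol (anomer mixture)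
Conditions: AgBF4 (1.5 equiv), 2,6-di-tert-butyl-4-methylpyridine (2 equiv), 10 (2 equiv), THF, −20 → 0 °C
Reagents that add atoms: none
Why: Thiophilic silver activation gives the cyclic C4 benzylic cation of the lactol, and Friedel–Crafts attack by the free phenol 10 at its only strongly activated CH (para to OH, ortho to OBn, the future C6 of ring D) from the face opposite the bulky 3-OTBS sets the 3,4-trans interflavan centre (4R), while Ag+ leaves the alcohols of 10 un-ionised (known silver-promoted coupling of 4-benzylsulfanyl flavan-3-ols, here on a lactol template).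

Step 7
Reactants: 12 the lactol from step 6; 13 1-(benzyloxy)-4-bromobenzene
Product: 15 (1S,2R,3R)-3-[3,4-bis(benzyloxy)-2-hydroxyphenyl]-3-{2,3-bis(benzyloxy)-5-[(1R,2S,3S)-3-[3,4-bis(benzyloxy)phenyl]-1,2-bis[(tert-butyldimethylsilyl)oxy]-3-hydroxypropyl]-4-hydroxyphenyl}-1-[4-(benzyloxy)phenyl]-2-[(tert-butyldimethylsilyl)oxy]propan-1-ol, via 4-(benzyloxy)phenylmagnesium bromide 14 (not isolated)
Conditions: 13, Mg, THF, 40 °C; then 12, THF, −78 → −20 °C (6 equiv of 14); aq NH4Cl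
Reagents that add atoms: none
Why: Grignard addition to the open aldehyde form of the upper lactol under Felkin–Anh control by the α-silyloxy group gives the 1,2-anti (1S) carbinol and installs ring B, leaving a bis(phenol) diol with each carbinol placed for six-membered ring closure.

Step 8
Reactants: 15 the seco bis(phenol) diol from step 7
Product: 16 (2R,3S,4R)-7,8-bis(benzyloxy)-2-[3,4-bis(benzyloxy)phenyl]-6-{(2R,3R,4R)-7,8-bis(benzyloxy)-2-[4-(benzyloxy)phenyl]-3-[(tert-butyldimethylsilyl)oxy]chroman-4-yl}-3,4-bis[(tert-butyldimethylsilyl)oxy]chromane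
Conditions: PPh3 (3 equiv), DIAD (3 equiv), toluene, 0 °C → rt
Reagents that add atoms: none
Why: Proposed new method: double intramolecular Mitsunobu etherification in which each phenoxide displaces the oxyphosphonium of the benzylic carbinol in a 6-exo-tet SN2 step with inversion, turning both (S)-carbinols into the 2,3-cis (2R) centres and closing pyran rings C and F in one operation; the only free alcohols are the two carbinols, and the closest known reaction is the Mitsunobu cyclisation of 1-aryl-3-(2-hydroxyaryl)propane-1,2-diols to flavan-3-ols.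

Step 9
Reactants: 16 the tris-silyl heptabenzyl biflavan from step 8
Product: 17 (2R,3R,4R)-7,8-bis(benzyloxy)-2-[3,4-bis(benzyloxy)phenyl]-6-{(2R,3R,4R)-7,8-bis(benzyloxy)-2-[4-(benzyloxy)phenyl]-3-hydroxychroman-4-yl}chromane-3,4-diol
Conditions: Bu4NF (6 equiv), THF, 0 °C → rt
Reagents that add atoms: none
Why: Fluoride desilylation of the three secondary silyl ethers while all phenols are still benzyl-protected and so not prone to oxidation; no stereocentre is affected (descriptor changes are priority changes only).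

Step 10
Reactants: 17 the heptabenzyl ether from step 9
Product: 18 (2R,3R,4R)-2-(3,4-dihydroxyphenyl)-6-[(2R,3R,4S)-3,7,8-trihydroxy-2-(4-hydroxyphenyl)chroman-4-yl]chromane-3,4,7,8-tetrol (CNP0275688.2)
Conditions: H2 (1 atm), Pd(OH)2/C, THF–MeOH, rt
Reagents that add atoms: none
Why: Catalytic hydrogenolysis of the seven aryl benzyl ethers under neutral conditions, which are known from benzylated proanthocyanidins to spare the cyclic benzylic C2–O bonds, the doubly benzylic C4–H and a free benzylic hydroxyl.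

## Compound list

1 | 2,3,4-trihydroxybenzaldehyde | O=Cc1ccc(O)c(O)c1O | starting material
2 | 3,4-bis(benzyloxy)-2-hydroxybenzaldehyde | O=Cc1ccc(OCc2ccccc2)c(OCc2ccccc2)c1O | intermediate
3 | (tert-butyldimethylsilyloxy)acetaldehyde | O=CCO[Si](C)(C)C(C)(C)C | starting material
4 | (2R,3R)-3-[3,4-bis(benzyloxy)-2-hydroxyphenyl]-2-[(tert-butyldimethylsilyl)oxy]-3-hydroxypropanal (open-chain anti-aldol adduct) | O=C[C@H](O[Si](C)(C)C(C)(C)C)[C@H](O)c1ccc(OCc2ccccc2)c(OCc2ccccc2)c1O | intermediate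
5 | (3R,4R)-7,8-bis(benzyloxy)-3-[(tert-butyldimethylsilyl)oxy]chromane-2,4-diol (3,4-cis; anomer mixture) | OC1Oc2c(ccc(OCc3ccccc3)c2OCc2ccccc2)[C@@H](O)[C@H]1O[Si](C)(C)C(C)(C)C | intermediate
6 | (3R,4R)-7,8-bis(benzyloxy)-2,3,4-tris[(tert-butyldimethylsilyl)oxy]chromane (tris-silyl ether) | CC(C)(C)[Si](C)(C)OC1Oc2c(ccc(OCc3ccccc3)c2OCc2ccccc2)[C@@H](O[Si](C)(C)C(C)(C)C)[C@H]1O[Si](C)(C)C(C)(C)C | intermediate
7 | (3R,4R)-7,8-bis(benzyloxy)-3,4-bis[(tert-butyldimethylsilyl)oxy]chroman-2-ol (anomer mixture) | OC1Oc2c(ccc(OCc3ccccc3)c2OCc2ccccc2)[C@@H](O[Si](C)(C)C(C)(C)C)[C@H]1O[Si](C)(C)C(C)(C)C | intermediate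
8 | 4-bromo-1,2-bis(benzyloxy)benzene | Brc1ccc(OCc2ccccc2)c(OCc2ccccc2)c1 | starting material
9 | 3,4-bis(benzyloxy)phenylmagnesium bromide | Br[Mg]c1ccc(OCc2ccccc2)c(OCc2ccccc2)c1 | intermediate
10 | (1S,2S,3R)-3-[3,4-bis(benzyloxy)-2-hydroxyphenyl]-1-[3,4-bis(benzyloxy)phenyl]-2,3-bis[(tert-butyldimethylsilyl)oxy]propan-1-ol | Oc1c(OCc2ccccc2)c(OCc2ccccc2)ccc1[C@@H](O[Si](C)(C)C(C)(C)C)[C@@H](O[Si](C)(C)C(C)(C)C)[C@@H](O)c1ccc(OCc2ccccc2)c(OCc2ccccc2)c1 | intermediate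
11 | (3S,4S)-4-(benzylsulfanyl)-7,8-bis(benzyloxy)-3-[(tert-butyldimethylsilyl)oxy]chroman-2-ol (3,4-trans; anomer mixture) | OC1Oc2c(ccc(OCc3ccccc3)c2OCc2ccccc2)[C@H](SCc2ccccc2)[C@H]1O[Si](C)(C)C(C)(C)C | intermediate
12 | (3R,4R)-7,8-bis(benzyloxy)-4-{2,3-bis(benzyloxy)-5-[(1R,2S,3S)-3-[3,4-bis(benzyloxy)phenyl]-1,2-bis[(tert-butyldimethylsilyl)oxy]-3-hydroxypropyl]-4-hydroxyphenyl}-3-[(tert-butyldimethylsilyl)oxy]chroman-2-ol (3,4-trans; anomer mixture) | OC1Oc2c(ccc(OCc3ccccc3)c2OCc2ccccc2)[C@H](c2cc([C@@H](O[Si](C)(C)C(C)(C)C)[C@@H](O[Si](C)(C)C(C)(C)C)[C@@H](O)c3ccc(OCc4ccccc4)c(OCc4ccccc4)c3)c(O)c(OCc3ccccc3)c2OCc2ccccc2)[C@H]1O[Si](C)(C)C(C)(C)C | intermediate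
13 | 1-(benzyloxy)-4-bromobenzene | Brc1ccc(OCc2ccccc2)cc1 | starting material
14 | 4-(benzyloxy)phenylmagnesium bromide | Br[Mg]c1ccc(OCc2ccccc2)cc1 | intermediate
15 | (1S,2R,3R)-3-[3,4-bis(benzyloxy)-2-hydroxyphenyl]-3-{2,3-bis(benzyloxy)-5-[(1R,2S,3S)-3-[3,4-bis(benzyloxy)phenyl]-1,2-bis[(tert-butyldimethylsilyl)oxy]-3-hydroxypropyl]-4-hydroxyphenyl}-1-[4-(benzyloxy)phenyl]-2-[(tert-butyldimethylsilyl)oxy]propan-1-ol | Oc1c(OCc2ccccc2)c(OCc2ccccc2)ccc1[C@H](c1cc([C@@H](O[Si](C)(C)C(C)(C)C)[C@@H](O[Si](C)(C)C(C)(C)C)[C@@H](O)c2ccc(OCc3ccccc3)c(OCc3ccccc3)c2)c(O)c(OCc2ccccc2)c1OCc1ccccc1)[C@@H](O[Si](C)(C)C(C)(C)C)[C@@H](O)c1ccc(OCc2ccccc2)cc1 | intermediate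
16 | (2R,3S,4R)-7,8-bis(benzyloxy)-2-[3,4-bis(benzyloxy)phenyl]-6-{(2R,3R,4R)-7,8-bis(benzyloxy)-2-[4-(benzyloxy)phenyl]-3-[(tert-butyldimethylsilyl)oxy]chroman-4-yl}-3,4-bis[(tert-butyldimethylsilyl)oxy]chromane | C(Oc1ccc([C@H]2Oc3c(ccc(OCc4ccccc4)c3OCc3ccccc3)[C@H](c3cc4c(c(OCc5ccccc5)c3OCc3ccccc3)O[C@H](c3ccc(OCc5ccccc5)c(OCc5ccccc5)c3)[C@H](O[Si](C)(C)C(C)(C)C)[C@@H]4O[Si](C)(C)C(C)(C)C)[C@H]2O[Si](C)(C)C(C)(C)C)cc1)c1ccccc1 | intermediate
17 | (2R,3R,4R)-7,8-bis(benzyloxy)-2-[3,4-bis(benzyloxy)phenyl]-6-{(2R,3R,4R)-7,8-bis(benzyloxy)-2-[4-(benzyloxy)phenyl]-3-hydroxychroman-4-yl}chromane-3,4-diol | C(Oc1ccc([C@H]2Oc3c(ccc(OCc4ccccc4)c3OCc3ccccc3)[C@H](c3cc4c(c(OCc5ccccc5)c3OCc3ccccc3)O[C@H](c3ccc(OCc5ccccc5)c(OCc5ccccc5)c3)[C@H](O)[C@@H]4O)[C@H]2O)cc1)c1ccccc1 | intermediate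
18 | (2R,3R,4R)-2-(3,4-dihydroxyphenyl)-6-[(2R,3R,4S)-3,7,8-trihydroxy-2-(4-hydroxyphenyl)chroman-4-yl]chromane-3,4,7,8-tetrol | Oc1ccc([C@H]2Oc3c(ccc(O)c3O)[C@H](c3cc4c(c(O)c3O)O[C@H](c3ccc(O)c(O)c3)[C@H](O)[C@@H]4O)[C@H]2O)cc1 | target

## Step count and risks

Total step count: 10. Longest linear sequence: 9 steps (1 → 2 → 5 → 7 → 10 → 12 → 15 → 16 → 17 → 18; step 5 is the side branch).

The three steps most likely to fail:

**Step 2.** The acceptor is an electron-rich, hydrogen-bonded aldehyde, so self-aldol of 3 and dehydration of the adduct can win. Fallback: reagent-controlled anti-oxyallylation instead of the aldol, setting out from 2 and coming back at 7.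
- Silylation of 2 (TBSCl, imidazole, DMF) gives 3,4-bis(benzyloxy)-2-[(tert-butyldimethylsilyl)oxy]benzaldehyde F1.
- Addition of [(E)-3-(diisopropylaminodimethylsilyl)allyl]diisopinocampheylborane at −78 °C (the pinene-derived enantiomer that gives the 1R centre), then oxidative work-up with H2O2/KF/KHCO3, gives the anti-diol (1R,2S)-1-{3,4-bis(benzyloxy)-2-[(tert-butyldimethylsilyl)oxy]phenyl}but-3-ene-1,2-diol F2.
- TBSOTf/2,6-lutidine gives the tris-silyl ether (1R,2S)-1-{3,4-bis(benzyloxy)-2-[(tert-butyldimethylsilyl)oxy]phenyl}-1,2-bis[(tert-butyldimethylsilyl)oxy]but-3-ene F3.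
- K2OsO2(OH)4 (cat.)/NaIO4/2,6-lutidine cleaves the vinyl group to (2R,3R)-3-{3,4-bis(benzyloxy)-2-[(tert-butyldimethylsilyl)oxy]phenyl}-2,3-bis[(tert-butyldimethylsilyl)oxy]propanal F4.
- KHF2 in MeOH removes only the aryl silyl ether and the freed phenol closes onto the aldehyde to give lactol 7.
- Thioether 11 is then made from 7 with the same thiol and ZnI2, since the benzylic silyl ether ionises like the alcohol.

**Step 6.** The open-chain phenol 10 is hindered, O-alkylation of the phenol or self-condensation of 11 may compete, and HBF4 may ionise the free carbinol of 10. Fallback: couple two closed lactols and open the lower one afterwards, setting out from 11 (with 7 as partner) and coming back at 12.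
- TBSOTf/2,6-lutidine converts 11 into (3S,4S)-4-(benzylsulfanyl)-7,8-bis(benzyloxy)-2,3-bis[(tert-butyldimethylsilyl)oxy]chromane F5.
- AgBF4-promoted Friedel–Crafts coupling of F5 with lactol 7 (2 equiv), which has no ionisable free benzylic alcohol, gives (3R,4R)-7,8-bis(benzyloxy)-6-{(3R,4R)-7,8-bis(benzyloxy)-2,3-bis[(tert-butyldimethylsilyl)oxy]chroman-4-yl}-3,4-bis[(tert-butyldimethylsilyl)oxy]chroman-2-ol F6. Only its lower unit is a free lactol.
- Grignard reagent 9 therefore opens only that ring (Felkin–Anh) to give (3R,4R)-7,8-bis(benzyloxy)-4-{2,3-bis(benzyloxy)-5-[(1R,2S,3S)-3-[3,4-bis(benzyloxy)phenyl]-1,2-bis[(tert-butyldimethylsilyl)oxy]-3-hydroxypropyl]-4-hydroxyphenyl}-2,3-bis[(tert-butyldimethylsilyl)oxy]chromane F7.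
- Bu4NF/AcOH at −20 °C removes the anomeric silyl group and returns 12.

**Step 8.** The para-benzyloxybenzylic oxyphosphonium ions may ionise (SN1), eroding the inversion, and the carbinols are hindered by the neighbouring silyl ethers.

## Further compounds

F1 | step 2 | 3,4-bis(benzyloxy)-2-[(tert-butyldimethylsilyl)oxy]benzaldehyde | O=Cc1ccc(OCc2ccccc2)c(OCc2ccccc2)c1O[Si](C)(C)C(C)(C)C
F2 | step 2 | (1R,2S)-1-{3,4-bis(benzyloxy)-2-[(tert-butyldimethylsilyl)oxy]phenyl}but-3-ene-1,2-diol | C=C[C@H](O)[C@H](O)c1ccc(OCc2ccccc2)c(OCc2ccccc2)c1O[Si](C)(C)C(C)(C)C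
F3 | step 2 | (1R,2S)-1-{3,4-bis(benzyloxy)-2-[(tert-butyldimethylsilyl)oxy]phenyl}-1,2-bis[(tert-butyldimethylsilyl)oxy]but-3-ene | C=C[C@H](O[Si](C)(C)C(C)(C)C)[C@H](O[Si](C)(C)C(C)(C)C)c1ccc(OCc2ccccc2)c(OCc2ccccc2)c1O[Si](C)(C)C(C)(C)C
F4 | step 2 | (2R,3R)-3-{3,4-bis(benzyloxy)-2-[(tert-butyldimethylsilyl)oxy]phenyl}-2,3-bis[(tert-butyldimethylsilyl)oxy]propanal | O=C[C@H](O[Si](C)(C)C(C)(C)C)[C@H](O[Si](C)(C)C(C)(C)C)c1ccc(OCc2ccccc2)c(OCc2ccccc2)c1O[Si](C)(C)C(C)(C)C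
F5 | step 6 | (3S,4S)-4-(benzylsulfanyl)-7,8-bis(benzyloxy)-2,3-bis[(tert-butyldimethylsilyl)oxy]chromane | CC(C)(C)[Si](C)(C)OC1Oc2c(ccc(OCc3ccccc3)c2OCc2ccccc2)[C@H](SCc2ccccc2)[C@H]1O[Si](C)(C)C(C)(C)C
F6 | step 6 | (3R,4R)-7,8-bis(benzyloxy)-6-{(3R,4R)-7,8-bis(benzyloxy)-2,3-bis[(tert-butyldimethylsilyl)oxy]chroman-4-yl}-3,4-bis[(tert-butyldimethylsilyl)oxy]chroman-2-ol | CC(C)(C)[Si](C)(C)OC1Oc2c(ccc(OCc3ccccc3)c2OCc2ccccc2)[C@H](c2cc3c(c(OCc4ccccc4)c2OCc2ccccc2)OC(O)[C@H](O[Si](C)(C)C(C)(C)C)[C@@H]3O[Si](C)(C)C(C)(C)C)[C@H]1O[Si](C)(C)C(C)(C)C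
F7 | step 6 | (3R,4R)-7,8-bis(benzyloxy)-4-{2,3-bis(benzyloxy)-5-[(1R,2S,3S)-3-[3,4-bis(benzyloxy)phenyl]-1,2-bis[(tert-butyldimethylsilyl)oxy]-3-hydroxypropyl]-4-hydroxyphenyl}-2,3-bis[(tert-butyldimethylsilyl)oxy]chromane | CC(C)(C)[Si](C)(C)OC1Oc2c(ccc(OCc3ccccc3)c2OCc2ccccc2)[C@H](c2cc([C@@H](O[Si](C)(C)C(C)(C)C)[C@@H](O[Si](C)(C)C(C)(C)C)[C@@H](O)c3ccc(OCc4ccccc4)c(OCc4ccccc4)c3)c(O)c(OCc3ccccc3)c2OCc2ccccc2)[C@H]1O[Si](C)(C)C(C)(C)C
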